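## Retrosynthetic overview

1. Target 32 ⇐ (desilylation, O-demethylation) silyl-protected 4-O-methyl bicycle 30 ⇐ (radical decarbonylation, hydrogen delivered to the exo face of C7) 7-formyl-7-prenyl bicycle 29.
2. 29 ⇐ one-pot (3+3) alkylative dearomatisation–annulation of the flat aroylphloroglucinol monomethyl ether 22 with the acetoxymethyl enal 26 (C1–C8 bond by Michael addition/acetate loss, then C5–C6 bond closes ring B), with the C7 enolate capped by prenyl bromide.
3. Enabling feature: ring A with C9 (C1–C2–C3–C4–C5–C9) is a dearomatised 2-aroylphloroglucinol. C1 and C5 are its two ring carbons ortho to the C9 oxygen and 1,3 to each other, so the C6–C7–C8 bridge of ring B (C1–C8–C7–C6–C5–C9) can be laid across an arene as a 1,3-bis-electrophile. With the C4 oxygen as a methyl ether, C1 is the only carbon between two phenoxides and receives CMe2.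
4. 22 ⇐ 5-methoxyresorcinol bis-MOM ether by three directed metalations (prenyl; iodide, then Negishi coupling with the zinc reagent from iodide 7; Weinreb amide 19). 7 ⇐ (S)-lactone 3 (Rh/BINAP conjugate addition), isopropenyllithium, CBS reduction.
5. Ring order: both benzene rings are bought; ring A is the phloroglucinol ring throughout; ring B is closed last, in step 17.

Key step: step 17

Remarks and assumptions:
- Locants C1–C9 are those of the bicyclo[3.3.1]nonane core of the target: C1 prenyl bridgehead, C2 ketone, C3 aroyl carbon, C4 enol carbon, C5 side-chain bridgehead, C6 CH2, C7 CH-prenyl, C8 CMe2, C9 bridging ketone. The same locants are used for the corresponding carbons of the aromatic precursors.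
- The target has the C7 prenyl group endo, on the side of the C2–C3–C4 bridge; this was derived from the SMILES, which corresponds to (1R,5R,7R) with a (2S,4R) side chain.
- The senses of induction of (S)-BINAP (step 1) and (S)-Me-CBS (step 4) are assigned by analogy with simpler substrates. If a first run shows the opposite sense, the mirror-image ligand is used. For the cinchona catalyst (step 17), the sense is not assigned in advance but taken from a first run.

## Route

Step 1
Reactants: 1 furan-2(5H)-one; 2 isopropenylboronic acid pinacol ester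
Product: 3 (S)-4-(prop-1-en-2-yl)dihydrofuran-2(3H)-one
Conditions: [Rh(cod)OH]2 (2.5 mol%), (S)-BINAP (6 mol%), dioxane/H2O 10:1, 50 °C
Reagents that add atoms: none
Why: Rhodium-catalysed asymmetric conjugate addition of an alkenylboron reagent (Hayashi–Miyaura reaction) to the butenolide; the (S)-BINAP–rhodium alkenyl species should add to one enantioface and set the future C2 stereocentre of the side chain, as in additions to cyclic enones and unsaturated lactones.

Step 2
Reactants: 3 (S)-4-(prop-1-en-2-yl)dihydrofuran-2(3H)-one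
Product: 4 (5S)-6-hydroxy-2-methyl-5-(prop-1-en-2-yl)hex-1-en-3-one
Conditions: 2-bromopropene, t-BuLi (2 equiv), Et2O, −78 °C; then 3, THF, −78 °C; aq. NH4Cl
Reagents that add atoms: isopropenyllithium, [Li]C(C)=C (made in the flask from 2-bromopropene, C=C(C)Br)
Why: Mono-addition of an alkenyllithium to a γ-lactone: the tetrahedral lithium alkoxide should persist at −78 °C and give the γ-hydroxy enone only on work-up, with the β-stereocentre untouched.

Step 3
Reactants: 4 (5S)-6-hydroxy-2-methyl-5-(prop-1-en-2-yl)hex-1-en-3-one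
Product: 5 (5S)-6-iodo-2-methyl-5-(prop-1-en-2-yl)hex-1-en-3-one
Conditions: PPh3, I2, imidazole, CH2Cl2, 0 °C
Reagents that add atoms: iodine, II
Why: Appel iodination of the primary alcohol under neutral conditions, which should leave the enone and the stereocentre alone.

Step 4
Reactants: 5 (5S)-6-iodo-2-methyl-5-(prop-1-en-2-yl)hex-1-en-3-one
Product: 6 (3R,5S)-6-iodo-2-methyl-5-(prop-1-en-2-yl)hex-1-en-3-ol
Conditions: (S)-Me-CBS (20 mol%), catecholborane, toluene, −78 °C; aqueous work-up
Reagents that add atoms: none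
Why: Corey–Bakshi–Shibata reduction: with the isopropenyl group as the large and the CH2 chain as the small ketone substituent, the (S)-oxazaborolidine should deliver hydride to the face that gives the (R)-allylic alcohol under reagent control, independent of the remote centre.

Step 5
Reactants: 6 (3R,5S)-6-iodo-2-methyl-5-(prop-1-en-2-yl)hex-1-en-3-ol
Product: 7 TBS ether of 6, tert-butyl{[(3R,5S)-6-iodo-2-methyl-5-(prop-1-en-2-yl)hex-1-en-3-yl]oxy}dimethylsilane
Conditions: TBSOTf, 2,6-lutidine, CH2Cl2, −78 °C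
Reagents that add atoms: tert-butyldimethylsilyl triflate, CC(C)(C)[Si](C)(C)OS(=O)(=O)C(F)(F)F
Why: Silylation of the secondary allylic alcohol with the silyl triflate is fast at −78 °C, so the primary iodide is not attacked by the base.

Step 6
Reactants: 8 5-methoxybenzene-1,3-diol
Product: 9 1-methoxy-3,5-bis(methoxymethoxy)benzene
Conditions: MOMCl, i-Pr2NEt, CH2Cl2, 0 °C → rt
Reagents that add atoms: chloromethyl methyl ether, COCCl
Why: Acetalisation of both phenols; the MOM groups are the directing groups for the three metalations and leave the methyl ether as the later C4 oxygen.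

Step 7
Reactants: 9 1-methoxy-3,5-bis(methoxymethoxy)benzene
Product: 11 5-methoxy-1,3-bis(methoxymethoxy)-2-(3-methylbut-2-en-1-yl)benzene, via aryllithium 10 (not isolated)
Conditions: n-BuLi, THF, 0 °C; CuI (10 mol%), prenyl bromide, −78 °C → rt
Reagents that add atoms: prenyl bromide, CC(C)=CCBr
Why: Directed ortho-metalation occurs at the carbon between the two OMOM groups, the strongest cooperative directing pair, and the aryllithium is alkylated by prenyl bromide (copper-assisted SN2).

Step 8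
Reactants: 11 5-methoxy-1,3-bis(methoxymethoxy)-2-(3-methylbut-2-en-1-yl)benzene
Product: 13 2-iodo-1-methoxy-3,5-bis(methoxymethoxy)-4-(3-methylbut-2-en-1-yl)benzene, via aryllithium 12 (not isolated)
Conditions: n-BuLi, TMEDA, THF, −78 → −20 °C; I2, −78 °C
Reagents that add atoms: iodine, II
Why: A second directed ortho-metalation at one of the two equivalent positions between OMe and OMOM, then iodination of the aryllithium.

Step 9
Reactants: 7 TBS-protected side-chain iodide; 13 aryl iodide
Product: 16 tert-butyl({(3R,5S)-6-[6-methoxy-2,4-bis(methoxymethoxy)-3-(3-methylbut-2-en-1-yl)phenyl]-2-methyl-5-(prop-1-en-2-yl)hex-1-en-3-yl}oxy)dimethylsilane, via alkyllithium 14 (not isolated), via alkylzinc chloride 15 (not isolated)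
Conditions: 7, t-BuLi (2.1 equiv), Et2O, −78 °C; ZnCl2, THF, −78 °C → rt; then 13, Pd(OAc)2 (3 mol%), SPhos (6 mol%), THF, 50 °C
Reagents that add atoms: none
Why: Negishi sp3–sp2 cross-coupling: polar iodine–lithium exchange at −78 °C avoids radical vinyl migration in the homoallylic chain, the alkylzinc tolerates the silyl ether, and a biarylphosphine–palladium catalyst couples it with the di-ortho-substituted aryl iodide; neither stereocentre is at a reacting carbon.

Step 10
Reactants: 17 methyl 3,4-dihydroxybenzoate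
Product: 18 methyl 3,4-bis[(triisopropylsilyl)oxy]benzoate
Conditions: TIPSOTf, 2,6-lutidine, CH2Cl2, 0 °C → rt
Reagents that add atoms: triisopropylsilyl triflate, CC(C)[Si](OS(=O)(=O)C(F)(F)F)(C(C)C)C(C)C
Why: Silylation of both catechol hydroxyls; the bulky aryl TIPS ethers should survive organolithium reagents, hydroxide at low temperature and radical conditions.

Step 11
Reactants: 18 methyl 3,4-bis[(triisopropylsilyl)oxy]benzoate
Product: 19 N-methoxy-N-methyl-3,4-bis[(triisopropylsilyl)oxy]benzamide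
Conditions: MeNH(OMe)·HCl, i-PrMgCl, THF, −20 °C
Reagents that add atoms: N,O-dimethylhydroxylamine hydrochloride, CNOC.Cl
Why: Direct conversion of the ester into the Weinreb amide by the chloromagnesium amide.

Step 12
Reactants: 16 side-chain arene; 19 Weinreb amide
Product: 21 {3-[(2S,4R)-4-[(tert-butyldimethylsilyl)oxy]-5-methyl-2-(prop-1-en-2-yl)hex-5-en-1-yl]-2-methoxy-4,6-bis(methoxymethoxy)-5-(3-methylbut-2-en-1-yl)phenyl}{3,4-bis[(triisopropylsilyl)oxy]phenyl}methanone, via aryllithium 20 (not isolated)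
Conditions: 16, s-BuLi, TMEDA, THF, −78 °C; then 19, −78 → 0 °C; aq. NH4Cl
Reagents that add atoms: none
Why: Third directed ortho-metalation at the last ring hydrogen (between OMe and OMOM), then acylation with the Weinreb amide, whose chelated tetrahedral adduct prevents over-addition.

Step 13
Reactants: 21 bis-MOM benzophenone
Product: 22 {3-[(2S,4R)-4-[(tert-butyldimethylsilyl)oxy]-5-methyl-2-(prop-1-en-2-yl)hex-5-en-1-yl]-4,6-dihydroxy-2-methoxy-5-(3-methylbut-2-en-1-yl)phenyl}{3,4-bis[(triisopropylsilyl)oxy]phenyl}methanone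
Conditions: ZnBr2, n-PrSH, CH2Cl2, 0 °C → rt
Reagents that add atoms: none
Why: Lewis acid/thiol cleavage of the two aryl MOM acetals (transfer of CH2OMe to sulfur), mild enough for the silyl ethers and for the prenyl and isopropenyl groups, which stronger protic acid would cyclise onto the phenols.

Step 14
Reactants: 23 diethyl 2-(propan-2-ylidene)propanedioate
Product: 24 2-(propan-2-ylidene)propane-1,3-diol
Conditions: DIBAL-H (4.5 equiv), CH2Cl2, −78 → 0 °C; aqueous Rochelle salt
Reagents that add atoms: none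
Why: 1,2-Reduction of both esters of the alkylidene malonate to the allylic diol.

Step 15
Reactants: 24 2-(propan-2-ylidene)propane-1,3-diol
Product: 25 2-(hydroxymethyl)-3-methylbut-2-enal
Conditions: activated MnO2, CH2Cl2, rt, stopped at mono-oxidation
Reagents that add atoms: none
Why: Allylic oxidation with MnO2; the first formyl group makes the alkene electron-poor, so the second allylic alcohol should be oxidised much more slowly.

Step 16
Reactants: 25 2-(hydroxymethyl)-3-methylbut-2-enal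
Product: 26 2-formyl-3-methylbut-2-en-1-yl acetate
Conditions: Ac2O, pyridine, DMAP (cat.), CH2Cl2, 0 °C
Reagents that add atoms: acetic anhydride, CC(=O)OC(C)=O
Why: Acetylation of the primary allylic alcohol installs the leaving group for the Michael addition–elimination.

Step 17
Reactants: 22 aroylphloroglucinol monomethyl ether; 26 2-formyl-3-methylbut-2-en-1-yl acetate
Product: 29 (1R,5R,7R)-7-formyl-7-prenyl 4-O-methyl bicycle (full name in the list), via dearomatised methylene aldehyde 27 (not isolated), via bicyclic aldehyde 28 (not isolated)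
Conditions: CsOH·H2O (6 equiv), naphthalene-2,7-diylbis(methylene)-bridged bis(O-allylcinchoninium) or bis(O-allylcinchonidinium) dibromide (20 mol%, whichever pseudo-enantiomer leads to the 1R,5R bicycle), CH2Cl2, −50 °C; then prenyl bromide, −50 → 0 °C
Reagents that add atoms: prenyl bromide, CC(C)=CCBr
Why: Under chiral phase-transfer conditions the bis-phenoxide of 22 adds through C1, the only ring carbon flanked by two phenoxide oxygens (C5 is flanked by one phenoxide and the OMe group, C3 carries the aroyl group), to the β-carbon of enal 26, and E1cB loss of acetate gives the dearomatised α-methylene aldehyde 27. The C5 carbon of its vinylogous enolate then closes ring B by a 6-endo-trig intramolecular Michael addition onto the terminal CH2 to give 28, whose C7 enolate, now the only acidic site, is C-alkylated by prenyl bromide to 29, which also blocks retro-Michael opening. The closest known reaction type is the alkylative dearomatisation–annulation of 3,5-dialkyl acylphloroglucinols with this same α-acetoxymethyl enal, including its enantioselective variant with dimeric cinchona ammonium salts, joined here to the phase-transfer α-allylation of α-branched aldehydes. C1 is set by the chiral ion pair in the first Michael addition; C5 follows from it because the three-atom tether can reach only the face of ring A that carries C8; the C7 prenyl group should enter from the open exo face, but this centre is re-set in step 18. The step needs C1 over C5 regioselectivity in the first C–C bond (secured by the C4 methyl ether and the smaller prenyl substituent), C5 over C3 and C over O selectivity in the ring closure (C3 is the stabilised aroyl-bearing terminus and O-addition is reversible), and C-alkylation at C7 (usual for allylic halides under phase transfer).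

Step 18
Reactants: 29 7-formyl-7-prenyl bicycle
Product: 30 (1R,5R,7R)-5-[(2S,4R)-4-[(tert-butyldimethylsilyl)oxy]-5-methyl-2-(prop-1-en-2-yl)hex-5-en-1-yl]-3-{3,4-bis[(triisopropylsilyl)oxy]benzoyl}-4-methoxy-8,8-dimethyl-1,7-bis(3-methylbut-2-en-1-yl)bicyclo[3.3.1]non-3-ene-2,9-dione
Conditions: tert-dodecanethiol (30 mol%), 1,1'-azobis(cyclohexanecarbonitrile) (20 mol%, in portions), PhCl, 110 °C
Reagents that add atoms: none
Why: Thiol-catalysed radical-chain decarbonylation: the thiyl radical abstracts the formyl hydrogen, the tertiary acyl radical loses CO, and the planar C7 radical takes hydrogen from the thiol on the open exo face of ring B (the endo face is screened by ring A, as in exo attack on bicyclo[3.3.1]nonan-3-ones), so the prenyl group is pushed endo and the (7R) centre is set by substrate control.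

Step 19
Reactants: 30 silyl-protected 4-O-methyl bicycle
Product: 31 (1R,5R,7R)-5-[(2S,4R)-4-[(tert-butyldimethylsilyl)oxy]-5-methyl-2-(prop-1-en-2-yl)hex-5-en-1-yl]-3-{3,4-bis[(triisopropylsilyl)oxy]benzoyl}-4-hydroxy-8,8-dimethyl-1,7-bis(3-methylbut-2-en-1-yl)bicyclo[3.3.1]non-3-ene-2,9-dione
Conditions: LiCl, DMSO, 120 °C; aq. NaH2PO4 work-up
Reagents that add atoms: none
Why: SN2 demethylation of the vinylogous methyl ester by chloride in hot DMSO, the standard unmasking of the enolised β-diketone in this compound class; no stereocentre is epimerisable.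

Step 20
Reactants: 31 tris-silyl ether of the target
Product: 32 target, (1R,5R,7R)-3-(3,4-dihydroxybenzoyl)-4-hydroxy-5-[(2S,4R)-4-hydroxy-5-methyl-2-(prop-1-en-2-yl)hex-5-en-1-yl]-8,8-dimethyl-1,7-bis(3-methylbut-2-en-1-yl)bicyclo[3.3.1]non-3-ene-2,9-dione
Conditions: TBAF, AcOH, THF, 0 °C → rt
Reagents that add atoms: none
Why: Fluoride cleaves the two aryl TIPS ethers and the allylic TBS ether; acetic acid buffers the phenoxides and the acidic enol, so no acid- or base-induced cyclisation onto the prenyl groups should occur.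

## Compound list

1 | furan-2(5H)-one | O=C1OCC=C1 | starting material
2 | 4,4,5,5-tetramethyl-2-(prop-1-en-2-yl)-1,3,2-dioxaborolane | CC(=C)B1OC(C)(C)C(C)(C)O1 | starting material
3 | (S)-4-(prop-1-en-2-yl)dihydrofuran-2(3H)-one | C=C(C)[C@H](CC1=O)CO1 | intermediate
4 | (5S)-6-hydroxy-2-methyl-5-(prop-1-en-2-yl)hex-1-en-3-one | C=C(C)[C@H](CC(=O)C(=C)C)CO | intermediate
5 | (5S)-6-iodo-2-methyl-5-(prop-1-en-2-yl)hex-1-en-3-one | C=C(C)[C@H](CC(=O)C(=C)C)CI | intermediate
6 | (3R,5S)-6-iodo-2-methyl-5-(prop-1-en-2-yl)hex-1-en-3-ol | C=C(C)[C@H](C[C@@H](O)C(=C)C)CI | intermediate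
7 | tert-butyl{[(3R,5S)-6-iodo-2-methyl-5-(prop-1-en-2-yl)hex-1-en-3-yl]oxy}dimethylsilane | C=C(C)[C@H](C[C@@H](O[Si](C)(C)C(C)(C)C)C(=C)C)CI | intermediate
8 | 5-methoxybenzene-1,3-diol | COc1cc(O)cc(O)c1 | starting material
9 | 1-methoxy-3,5-bis(methoxymethoxy)benzene | COCOc1cc(OC)cc(OCOC)c1 | intermediate
10 | [4-methoxy-2,6-bis(methoxymethoxy)phenyl]lithium | [Li]c1c(OCOC)cc(OC)cc1OCOC | intermediate (not isolated)
11 | 5-methoxy-1,3-bis(methoxymethoxy)-2-(3-methylbut-2-en-1-yl)benzene | COCOc1cc(OC)cc(OCOC)c1CC=C(C)C | intermediate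
12 | [6-methoxy-2,4-bis(methoxymethoxy)-3-(3-methylbut-2-en-1-yl)phenyl]lithium | [Li]c1c(OC)cc(OCOC)c(CC=C(C)C)c1OCOC | intermediate (not isolated)
13 | 2-iodo-1-methoxy-3,5-bis(methoxymethoxy)-4-(3-methylbut-2-en-1-yl)benzene | Ic1c(OC)cc(OCOC)c(CC=C(C)C)c1OCOC | intermediate
14 | {(2S,4R)-4-[(tert-butyldimethylsilyl)oxy]-5-methyl-2-(prop-1-en-2-yl)hex-5-en-1-yl}lithium | C=C(C)[C@H](C[C@@H](O[Si](C)(C)C(C)(C)C)C(=C)C)C[Li] | intermediate (not isolated)
15 | {(2S,4R)-4-[(tert-butyldimethylsilyl)oxy]-5-methyl-2-(prop-1-en-2-yl)hex-5-en-1-yl}zinc chloride | C=C(C)[C@H](C[C@@H](O[Si](C)(C)C(C)(C)C)C(=C)C)C[Zn]Cl | intermediate (not isolated)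
16 | tert-butyl({(3R,5S)-6-[6-methoxy-2,4-bis(methoxymethoxy)-3-(3-methylbut-2-en-1-yl)phenyl]-2-methyl-5-(prop-1-en-2-yl)hex-1-en-3-yl}oxy)dimethylsilane | C=C(C)[C@H](C[C@@H](O[Si](C)(C)C(C)(C)C)C(=C)C)Cc1c(OC)cc(OCOC)c(CC=C(C)C)c1OCOC | intermediate
17 | methyl 3,4-dihydroxybenzoate | COC(=O)c1ccc(O)c(O)c1 | starting material
18 | methyl 3,4-bis[(triisopropylsilyl)oxy]benzoate | COC(=O)c1ccc(O[Si](C(C)C)(C(C)C)C(C)C)c(O[Si](C(C)C)(C(C)C)C(C)C)c1 | intermediate
19 | N-methoxy-N-methyl-3,4-bis[(triisopropylsilyl)oxy]benzamide | CON(C)C(=O)c1ccc(O[Si](C(C)C)(C(C)C)C(C)C)c(O[Si](C(C)C)(C(C)C)C(C)C)c1 | intermediate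
20 | aryllithium of 16, lithiated at the ring carbon between OMe and OMOM | C=C(C)[C@H](C[C@@H](O[Si](C)(C)C(C)(C)C)C(=C)C)Cc1c(OC)c([Li])c(OCOC)c(CC=C(C)C)c1OCOC | intermediate (not isolated)
21 | {3-[(2S,4R)-4-[(tert-butyldimethylsilyl)oxy]-5-methyl-2-(prop-1-en-2-yl)hex-5-en-1-yl]-2-methoxy-4,6-bis(methoxymethoxy)-5-(3-methylbut-2-en-1-yl)phenyl}{3,4-bis[(triisopropylsilyl)oxy]phenyl}methanone | C=C(C)[C@H](C[C@@H](O[Si](C)(C)C(C)(C)C)C(=C)C)Cc1c(OC)c(C(=O)c2ccc(O[Si](C(C)C)(C(C)C)C(C)C)c(O[Si](C(C)C)(C(C)C)C(C)C)c2)c(OCOC)c(CC=C(C)C)c1OCOC | intermediate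
22 | {3-[(2S,4R)-4-[(tert-butyldimethylsilyl)oxy]-5-methyl-2-(prop-1-en-2-yl)hex-5-en-1-yl]-4,6-dihydroxy-2-methoxy-5-(3-methylbut-2-en-1-yl)phenyl}{3,4-bis[(triisopropylsilyl)oxy]phenyl}methanone | C=C(C)[C@H](C[C@@H](O[Si](C)(C)C(C)(C)C)C(=C)C)Cc1c(OC)c(C(=O)c2ccc(O[Si](C(C)C)(C(C)C)C(C)C)c(O[Si](C(C)C)(C(C)C)C(C)C)c2)c(O)c(CC=C(C)C)c1O | intermediate
23 | diethyl 2-(propan-2-ylidene)propanedioate | CCOC(=O)C(=C(C)C)C(=O)OCC | starting material
24 | 2-(propan-2-ylidene)propane-1,3-diol | CC(C)=C(CO)CO | intermediate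
25 | 2-(hydroxymethyl)-3-methylbut-2-enal | CC(C)=C(CO)C=O | intermediate
26 | 2-formyl-3-methylbut-2-en-1-yl acetate | CC(=O)OCC(C=O)=C(C)C | intermediate
27 | 6-(3-formyl-2-methylbut-3-en-2-yl)-5-hydroxy-3-methoxy-6-(3-methylbut-2-en-1-yl)-4-[(2S,4R)-4-[(tert-butyldimethylsilyl)oxy]-5-methyl-2-(prop-1-en-2-yl)hex-5-en-1-yl]-2-{3,4-bis[(triisopropylsilyl)oxy]benzoyl}cyclohexa-2,4-dien-1-one, quaternary carbon configured as in 29 | C=C(C)[C@H](C[C@@H](O[Si](C)(C)C(C)(C)C)C(=C)C)CC1=C(O)[C@@](CC=C(C)C)(C(C)(C)C(=C)C=O)C(=O)C(C(=O)c2ccc(O[Si](C(C)C)(C(C)C)C(C)C)c(O[Si](C(C)C)(C(C)C)C(C)C)c2)=C1OC | intermediate (not isolated)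
28 | (1R,5R)-5-[(2S,4R)-4-[(tert-butyldimethylsilyl)oxy]-5-methyl-2-(prop-1-en-2-yl)hex-5-en-1-yl]-3-{3,4-bis[(triisopropylsilyl)oxy]benzoyl}-4-methoxy-8,8-dimethyl-1-(3-methylbut-2-en-1-yl)-2,9-dioxobicyclo[3.3.1]non-3-ene-7-carbaldehyde, C7 epimers | C=C(C)[C@H](C[C@@H](O[Si](C)(C)C(C)(C)C)C(=C)C)C[C@@]12CC(C=O)C(C)(C)[C@@](CC=C(C)C)(C(=O)C(C(=O)c3ccc(O[Si](C(C)C)(C(C)C)C(C)C)c(O[Si](C(C)C)(C(C)C)C(C)C)c3)=C1OC)C2=O | intermediate (not isolated)
29 | (1R,5R,7R)-5-[(2S,4R)-4-[(tert-butyldimethylsilyl)oxy]-5-methyl-2-(prop-1-en-2-yl)hex-5-en-1-yl]-3-{3,4-bis[(triisopropylsilyl)oxy]benzoyl}-4-methoxy-8,8-dimethyl-1,7-bis(3-methylbut-2-en-1-yl)-2,9-dioxobicyclo[3.3.1]non-3-ene-7-carbaldehyde (formyl endo, prenyl exo) | C=C(C)[C@H](C[C@@H](O[Si](C)(C)C(C)(C)C)C(=C)C)C[C@@]12C[C@@](CC=C(C)C)(C=O)C(C)(C)[C@@](CC=C(C)C)(C(=O)C(C(=O)c3ccc(O[Si](C(C)C)(C(C)C)C(C)C)c(O[Si](C(C)C)(C(C)C)C(C)C)c3)=C1OC)C2=O | intermediate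
30 | (1R,5R,7R)-5-[(2S,4R)-4-[(tert-butyldimethylsilyl)oxy]-5-methyl-2-(prop-1-en-2-yl)hex-5-en-1-yl]-3-{3,4-bis[(triisopropylsilyl)oxy]benzoyl}-4-methoxy-8,8-dimethyl-1,7-bis(3-methylbut-2-en-1-yl)bicyclo[3.3.1]non-3-ene-2,9-dione | C=C(C)[C@H](C[C@@H](O[Si](C)(C)C(C)(C)C)C(=C)C)C[C@@]12C[C@@H](CC=C(C)C)C(C)(C)[C@@](CC=C(C)C)(C(=O)C(C(=O)c3ccc(O[Si](C(C)C)(C(C)C)C(C)C)c(O[Si](C(C)C)(C(C)C)C(C)C)c3)=C1OC)C2=O | intermediate
31 | (1R,5R,7R)-5-[(2S,4R)-4-[(tert-butyldimethylsilyl)oxy]-5-methyl-2-(prop-1-en-2-yl)hex-5-en-1-yl]-3-{3,4-bis[(triisopropylsilyl)oxy]benzoyl}-4-hydroxy-8,8-dimethyl-1,7-bis(3-methylbut-2-en-1-yl)bicyclo[3.3.1]non-3-ene-2,9-dione | C=C(C)[C@H](C[C@@H](O[Si](C)(C)C(C)(C)C)C(=C)C)C[C@@]12C[C@@H](CC=C(C)C)C(C)(C)[C@@](CC=C(C)C)(C(=O)C(C(=O)c3ccc(O[Si](C(C)C)(C(C)C)C(C)C)c(O[Si](C(C)C)(C(C)C)C(C)C)c3)=C1O)C2=O | intermediate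
32 | (1R,5R,7R)-3-(3,4-dihydroxybenzoyl)-4-hydroxy-5-[(2S,4R)-4-hydroxy-5-methyl-2-(prop-1-en-2-yl)hex-5-en-1-yl]-8,8-dimethyl-1,7-bis(3-methylbut-2-en-1-yl)bicyclo[3.3.1]non-3-ene-2,9-dione | C=C(C)[C@H](C[C@@H](O)C(=C)C)C[C@@]12C[C@@H](CC=C(C)C)C(C)(C)[C@@](CC=C(C)C)(C(=O)C(C(=O)c3ccc(O)c(O)c3)=C1O)C2=O | target

## Step count and risks

Total step count: 20. Longest linear sequence: 12 steps (steps 1–5, 9, 12, 13, 17–20).

**Steps most likely to fail**

1. Step 17. What may go wrong: the first C–C bond forms at C5 instead of C1, the ion pair gives incomplete facial control, or the hindered C7 enolate undergoes O-alkylation or retro-Michael opening in the one-pot instead of C-prenylation. Fallback: the sequence is taken apart and the C7 prenyl group is brought in by palladium instead of SN2 alkylation. Setting out from 22 and 26, the annulation is run without prenyl bromide and quenched cold, so that bicyclic aldehyde 28 is isolated. Its potassium enolate (KHMDS, THF, −78 °C) is O-acylated with 3-methylbut-2-en-1-yl chloroformate to the prenyl enol carbonate F1. Pd(PPh3)4 in THF then effects the Tsuji decarboxylative allylation, in which the enolate/π-prenylpalladium pair should join at C7 and the unsubstituted allyl terminus, and the route is rejoined at 29.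

2. Step 18. What may go wrong: hydrogen abstraction from the hindered formyl group is slow and the chain collapses, the thiyl radical adds to the isopropenyl groups, or hydrogen transfer to the C7 radical is not fully exo-selective. Fallback: the C7 radical is generated from a carboxyl group. Setting out from 29, Pinnick oxidation (NaClO2, NaH2PO4, 2-methylbut-2-ene, t-BuOH/H2O) gives the carboxylic acid F2. DCC and 2-mercaptopyridine N-oxide give the Barton ester F3. Visible-light photolysis with 2-methylpropane-2-thiol in benzene (Barton reductive decarboxylation) returns to 30, with hydrogen again delivered to the exo face.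

3. Step 12. What may go wrong: benzylic deprotonation at the prenyl or side-chain CH2 competes with ring metalation of the fully substituted arene. Fallback: the aroyl group is introduced by electrophilic substitution of a phenoxide instead of by metalation. Setting out from 16, ZnBr2/n-PrSH removes the MOM groups to give the resorcinol F4. Its bromomagnesium phenoxide (EtMgBr, toluene) is hydroxyalkylated at the only free ring carbon, ortho to the phenoxide, by 3,4-bis[(triisopropylsilyl)oxy]benzaldehyde F5 (from 3,4-dihydroxybenzaldehyde and TIPSOTf), giving the diaryl carbinol F6. MnO2 oxidation of F6 rejoins the route at 22.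

Further compounds
F1 | step 17 | prenyl enol carbonate of 28, [(1R,5R)-bicycle]-7-ylidenemethyl 3-methylbut-2-en-1-yl carbonate | C=C(C)[C@H](C[C@@H](O[Si](C)(C)C(C)(C)C)C(=C)C)C[C@@]12CC(=COC(=O)OCC=C(C)C)C(C)(C)[C@@](CC=C(C)C)(C(=O)C(C(=O)c3ccc(O[Si](C(C)C)(C(C)C)C(C)C)c(O[Si](C(C)C)(C(C)C)C(C)C)c3)=C1OC)C2=O
F2 | step 18 | 7-carboxylic acid corresponding to aldehyde 29 | C=C(C)[C@H](C[C@@H](O[Si](C)(C)C(C)(C)C)C(=C)C)C[C@@]12C[C@@](CC=C(C)C)(C(=O)O)C(C)(C)[C@@](CC=C(C)C)(C(=O)C(C(=O)c3ccc(O[Si](C(C)C)(C(C)C)C(C)C)c(O[Si](C(C)C)(C(C)C)C(C)C)c3)=C1OC)C2=O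
F3 | step 18 | 2-thioxopyridin-1(2H)-yl ester (Barton ester) of F2 | C=C(C)[C@H](C[C@@H](O[Si](C)(C)C(C)(C)C)C(=C)C)C[C@@]12C[C@@](CC=C(C)C)(C(=O)On4ccccc4=S)C(C)(C)[C@@](CC=C(C)C)(C(=O)C(C(=O)c3ccc(O[Si](C(C)C)(C(C)C)C(C)C)c(O[Si](C(C)C)(C(C)C)C(C)C)c3)=C1OC)C2=O
F4 | step 12 | 4-[(2S,4R)-4-[(tert-butyldimethylsilyl)oxy]-5-methyl-2-(prop-1-en-2-yl)hex-5-en-1-yl]-5-methoxy-2-(3-methylbut-2-en-1-yl)benzene-1,3-diol | C=C(C)[C@H](C[C@@H](O[Si](C)(C)C(C)(C)C)C(=C)C)Cc1c(OC)cc(O)c(CC=C(C)C)c1O
F5 | step 12 | 3,4-bis[(triisopropylsilyl)oxy]benzaldehyde | O=Cc1ccc(O[Si](C(C)C)(C(C)C)C(C)C)c(O[Si](C(C)C)(C(C)C)C(C)C)c1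
F6 | step 12 | diaryl carbinol corresponding to ketone 22 (carbinol epimers) | C=C(C)[C@H](C[C@@H](O[Si](C)(C)C(C)(C)C)C(=C)C)Cc1c(OC)c(C(O)c2ccc(O[Si](C(C)C)(C(C)C)C(C)C)c(O[Si](C(C)C)(C(C)C)C(C)C)c2)c(O)c(CC=C(C)C)c1O
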